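Read the noon and autumn runs by counting partner, and then ask which concentration sets the rate of what follows.

common to all: substrate 0.40 M
- noon: partner 0.40 M; capture agent 0.56 M; run made earlier
- autumn: partner 0.40 M; capture agent 0.88 M; run made earlier
- flask: partner 0.400 M; capture agent 0.400 M; time 20 min

| run | time / min | first product / % | double product / % | substrate / % |
|---|---|---|---|---|
| noon | 0.667 | 21 | 5 | 70 |
| noon | 2.00 | 23 | 22 | 52 |
| noon | 3.00 | 21 | 26 | 46 |
| noon | 5.00 | 23 | 31 | 38 |
| noon | 8.00 | 16 | 35 | 40 |
| noon | 10.0 | 10 | 35 | 35 |
| noon | 12.0 | 13 | 36 | 37 |
| autumn | 1.00 | 20 | 10 | 65 |
| autumn | 1.33 | 23 | 18 | 60 |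
| autumn | 2.00 | 24 | 25 | 53 |
| autumn | 3.00 | 21 | 29 | 48 |
| autumn | 5.00 | 18 | 37 | 41 |
| autumn | 8.00 | 13 | 36 | 40 |
| autumn | 12.0 | 13 | 36 | 37 |

(each reading ± 2 percentage points)

1. equivalents of partner to substrate, everything else as given, that leave most first product at 20 min
2. the amount of first product then, in percent of the substrate charged
3. the amount of first product with the amounts as given

- the numbers in the tables scatter by 2 percentage points (one standard deviation)

- I took partner as the limiting reagent: one partner goes into a first product and two into a double product. The substrate in the noon run levelled near 37 %, so at one equivalent of partner the count allowed 26.0 % of the charge as first product, before any loss.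
- I started the clock at 5.00 min, when substrate read 38 % at noon and 41 % in autumn, close to its level, and first product read 23 % and 18 %, a mean of 20.5 %. Both runs read 13 % at 12.0 min. That gave a loss of 0.0651 min⁻¹, and carried on to 20 min it left 7.72 %.
- The weak link was that rate, read at 1.40 and 2.20 equivalents of capture agent, while this flask has 1.00.
- Even by the count, first product stood less than the capture agent of this flask, so a capture would be pseudo-first-order. I therefore defined the tail constant, the fractional loss per minute for each equivalent of capture agent 0.0361 min⁻¹.
- At 12.0 min it puts first product at 14.4 % in the noon run and 11.7 % in the autumn run, each within one scatter of the reading, so the runs could not exclude it. For this flask I committed to 11.9 % at the amounts as given.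
- The forecast put the best partner at 0.85 equiv, the first product there at 10.5 %, and the first product at the amounts as given at 9.5 %, holding that “M decays independently”.
- The flask gave 0.751 equiv as the best partner, 12.7 % of first product there, and 12.1 % at the amounts as given, so the forecast stood within its margins.

    substrate + partner → first product (k = 0.0230 M⁻¹ s⁻¹)
    partner + first product → double product (k = 0.0488 M⁻¹ s⁻¹)
    first product + capture agent → trapped intermediate (k = 0.00130 M⁻¹ s⁻¹)
    first product → decomposed reagent (k = 1.08 × 10⁻⁴ s⁻¹)

- In the neighbouring flask, capture agent went up to 1.0 M, which is 2.50 equiv, with partner and time held. The tail constant gave 5.28 % of first product, and that neighbouring flask gave 5.70 %, with trapped intermediate at 19.2 %.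

(The numbers in the tables were computed for an exercise, and the scatter is random.)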